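**Retrosynthetic overview**
1. Kuraridin 17 ⇐ tris-MOM ether 16 ⇐ aryl–C(=O) bond: ring A aryllithium 15 (from phenol 11) + ring B Weinreb cinnamamide 14.
2. The prenyl arm of the lavandulyl group in 11 ⇐ the lactone carbonyl of benzoxepinone 9 (partial reduction, isopropylidene Wittig).
3. Key bond ArCH2–C*H of 9 ⇐ o-quinone methide 8 (electrophilic CH2) + dienal 7, whose normally electrophilic β-carbon becomes the nucleophile as a carbene-bound homoenolate; a chiral triazolium sets the only stereocentre.
4. 8 ⇐ sulfone 5 ⇐ 2,4,6-trihydroxybenzaldehyde 1; 7 ⇐ methacrolein 6; 14 ⇐ 2,4-dihydroxybenzaldehyde 12.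
5. Ring order: rings A and B are bought; the only ring made is the temporary seven-membered lactone (step 5), opened again in step 6.

Assumption: the (5aS,10bR)-aminoindanol triazolium named in step 5 is taken to give the (4S)-lactone 9; this sense is assigned by analogy, and if experiment shows the opposite, the commercial (5aR,10bS) salt is used with nothing else changed.

**Step 1**
Reactants: 1 2,4,6-trihydroxybenzaldehyde
Product: 2 2,6-dihydroxy-4-methoxybenzaldehyde
Conditions: Me2SO4 (1.0 equiv), K2CO3 (1.0 equiv), acetone, 0 °C → rt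
Reagents that add atoms: dimethyl sulfate, COS(=O)(=O)OC
Why: The 4-OH (para to the formyl group and not hydrogen-bonded to it) is the most acidic and gives the most nucleophilic phenoxide, so one equivalent of Me2SO4 gives selective Williamson mono-O-methylation.

**Step 2**
Reactants: 2 2,6-dihydroxy-4-methoxybenzaldehyde
Product: 3 2-hydroxy-4-methoxy-6-(methoxymethoxy)benzaldehyde
Conditions: MOMCl (1.1 equiv), i-Pr2NEt (1.5 equiv), CH2Cl2, 0 °C
Reagents that add atoms: chloromethyl methyl ether, COCCl
Why: Once one of the two equivalent hydroxyls is alkylated the other is locked in a hydrogen bond to the aldehyde and is inert under these conditions, so the Williamson-type acetalisation stops at the mono-MOM ether.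

**Step 3**
Reactants: 3 2-hydroxy-4-methoxy-6-(methoxymethoxy)benzaldehyde
Product: 5 5-methoxy-3-(methoxymethoxy)-2-[(4-methylbenzenesulfonyl)methyl]phenol, via salicyl alcohol 4 (not isolated)
Conditions: NaBH4, THF/MeOH, 0 °C; then TolSO2Na (3 equiv), AcOH, rt
Reagents that add atoms: sodium 4-methylbenzenesulfinate, Cc1ccc(cc1)S(=O)[O-].[Na+]
Why: Borohydride reduction gives the electron-rich salicyl alcohol 4, which ionises in acetic acid to a stabilised benzylic cation/quinone methide that the sulfinate captures at sulfur (acid-mediated benzylic substitution), giving a bench-stable quinone-methide precursor.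

**Step 4**
Reactants: 6 methacrolein (2-methylprop-2-enal)
Product: 7 (2E)-4-methylpenta-2,4-dienal
Conditions: Ph3P=CHCHO (1 equiv), 6 (3 equiv), toluene, 60 °C, sealed vessel; distil
Reagents that add atoms: (triphenylphosphoranylidene)acetaldehyde, O=CC=P(c1ccccc1)(c1ccccc1)c1ccccc1
Why: Wittig olefination with the formyl-stabilised ylide gives the (E)-enal, and the excess of volatile methacrolein suppresses a second homologation.

**Step 5**
Reactants: 5 5-methoxy-3-(methoxymethoxy)-2-[(4-methylbenzenesulfonyl)methyl]phenol; 7 (2E)-4-methylpenta-2,4-dienal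
Product: 9 (4S)-8-methoxy-6-(methoxymethoxy)-4-(prop-1-en-2-yl)-4,5-dihydro-1-benzoxepin-2(3H)-one, via ortho-quinone methide 8 (not isolated)
Conditions: 7 (2 equiv), (5aS,10bR)-2-mesityl-5a,10b-dihydro-4H,6H-indeno[2,1-b][1,2,4]triazolo[4,3-d][1,4]oxazin-2-ium tetrafluoroborate (15 mol %), Cs2CO3 (1.5 equiv), 4 Å MS, THF, 0 °C → rt, 5 added over 6 h
Reagents that add atoms: none
Why: Proposed new method: carbonate deprotonates 5 and sulfinate leaves to give quinone methide 8 at low concentration, while the carbene adds to 7 to form a Breslow-type dienol whose β-carbon (electrophilic in the free enal) attacks the electrophilic exocyclic CH2 of 8 from the face left open by the indane wall, and the resulting acyl azolium is captured by the phenoxide to close the lactone and release the carbene, so the single stereocentre is set as (S) by catalyst control; the closest known reaction type is the carbene-catalysed enantioselective formal [4+3] annulation of enal homoenolates with in-situ-generated o-quinone methides to benzoxopinones, extended here to a sulfone-derived trioxygenated quinone methide and a dienal.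

**Step 6**
Reactants: 9 (4S)-8-methoxy-6-(methoxymethoxy)-4-(prop-1-en-2-yl)-4,5-dihydro-1-benzoxepin-2(3H)-one
Product: 11 5-methoxy-3-(methoxymethoxy)-2-[(2R)-5-methyl-2-(prop-1-en-2-yl)hex-4-en-1-yl]phenol, via lactol 10 (not isolated)
Conditions: i-Bu2AlH (1.1 equiv), toluene, −78 °C; then Ph3P=CMe2 (4 equiv, from i-PrPPh3I and n-BuLi, THF), −78 °C → rt; aq KNaC4H4O6
Reagents that add atoms: isopropyltriphenylphosphonium iodide, CC(C)[P+](c1ccccc1)(c1ccccc1)c1ccccc1.[I-]
Why: One-pot partial reduction of the aryl lactone to the aluminium hemiacetal (lactol level) followed by Wittig olefination of the aldehyde it releases turns CH2–C(=O)O into the prenyl arm and frees the phenol, while the stereocentre (β to the carbonyl) is untouched and becomes (R) only through the change in CIP priorities.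

**Step 7**
Reactants: 12 2,4-dihydroxybenzaldehyde
Product: 13 2,4-bis(methoxymethoxy)benzaldehyde
Conditions: NaH (2.4 equiv), MOMCl (2.4 equiv), DMF, 0 °C → rt
Reagents that add atoms: chloromethyl methyl ether, COCCl
Why: Double Williamson-type O-alkylation of the bis-phenoxide, with NaH used because the chelated 2-OH does not react under amine-base conditions.

**Step 8**
Reactants: 13 2,4-bis(methoxymethoxy)benzaldehyde
Product: 14 (2E)-3-[2,4-bis(methoxymethoxy)phenyl]-N-methoxy-N-methylprop-2-enamide
Conditions: (EtO)2P(O)CH2C(O)N(OMe)Me (1.2 equiv), NaH (1.2 equiv), THF, 0 °C → rt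
Reagents that add atoms: diethyl {2-[methoxy(methyl)amino]-2-oxoethyl}phosphonate, CCOP(=O)(CC(=O)N(C)OC)OCC
Why: Horner–Wadsworth–Emmons olefination with a stabilised phosphonate gives the (E)-enamide selectively.

**Step 9**
Reactants: 11 5-methoxy-3-(methoxymethoxy)-2-[(2R)-5-methyl-2-(prop-1-en-2-yl)hex-4-en-1-yl]phenol; 14 (2E)-3-[2,4-bis(methoxymethoxy)phenyl]-N-methoxy-N-methylprop-2-enamide
Product: 16 (2E)-3-[2,4-bis(methoxymethoxy)phenyl]-1-{4-hydroxy-6-methoxy-2-(methoxymethoxy)-3-[(2R)-5-methyl-2-(prop-1-en-2-yl)hex-4-en-1-yl]phenyl}prop-2-en-1-one, via dilithio arene 15 (not isolated)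
Conditions: n-BuLi (2.3 equiv), THF, 0 °C → rt; then 14 (1.2 equiv), −78 → 0 °C; aq NH4Cl
Reagents that add atoms: none
Why: After O-lithiation, directed ortho-metalation removes the ring hydrogen flanked by OMOM and OMe and the aryllithium adds 1,2 to the Weinreb amide to give a chelated adduct that releases the (E)-enone only on work-up (Weinreb ketone synthesis); acylation at the other free ring position would give an isomer that yields the same target on MOM removal.

**Step 10**
Reactants: 16 (2E)-3-[2,4-bis(methoxymethoxy)phenyl]-1-{4-hydroxy-6-methoxy-2-(methoxymethoxy)-3-[(2R)-5-methyl-2-(prop-1-en-2-yl)hex-4-en-1-yl]phenyl}prop-2-en-1-one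
Product: 17 kuraridin, (2E)-1-{2,4-dihydroxy-6-methoxy-3-[(2R)-5-methyl-2-(prop-1-en-2-yl)hex-4-en-1-yl]phenyl}-3-(2,4-dihydroxyphenyl)prop-2-en-1-one
Conditions: 3 M aq HCl/MeOH (1:5), rt, dark
Reagents that add atoms: none
Why: Acid-catalysed acetal methanolysis removes all three MOM groups, and dilute acid at room temperature in the dark is chosen to spare the lavandulyl alkenes and to avoid flavanone closure or E/Z isomerisation of the 2'-hydroxychalcone.

**Compound list**
1 | 2,4,6-trihydroxybenzaldehyde | O=Cc1c(O)cc(O)cc1O | starting material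
2 | 2,6-dihydroxy-4-methoxybenzaldehyde | O=Cc1c(O)cc(OC)cc1O | intermediate
3 | 2-hydroxy-4-methoxy-6-(methoxymethoxy)benzaldehyde | O=Cc1c(O)cc(OC)cc1OCOC | intermediate
4 | 2-(hydroxymethyl)-5-methoxy-3-(methoxymethoxy)phenol (salicyl alcohol, not isolated) | OCc1c(O)cc(OC)cc1OCOC | intermediate
5 | 5-methoxy-3-(methoxymethoxy)-2-[(4-methylbenzenesulfonyl)methyl]phenol | Cc1ccc(cc1)S(=O)(=O)Cc1c(O)cc(OC)cc1OCOC | intermediate
6 | methacrolein (2-methylprop-2-enal) | C=C(C)C=O | starting material
7 | (2E)-4-methylpenta-2,4-dienal | C=C(C)/C=C/C=O | intermediate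
8 | 3-methoxy-5-(methoxymethoxy)-6-methylidenecyclohexa-2,4-dien-1-one (ortho-quinone methide, not isolated) | C=C1C(=O)C=C(OC)C=C1OCOC | intermediate
9 | (4S)-8-methoxy-6-(methoxymethoxy)-4-(prop-1-en-2-yl)-4,5-dihydro-1-benzoxepin-2(3H)-one | C=C(C)[C@@H]1CC(=O)Oc2cc(OC)cc(OCOC)c2C1 | intermediate
10 | (4S)-8-methoxy-6-(methoxymethoxy)-4-(prop-1-en-2-yl)-2,3,4,5-tetrahydro-1-benzoxepin-2-ol (lactol, both C2 epimers, formed as its aluminium alkoxide, not isolated) | C=C(C)[C@@H]1CC(O)Oc2cc(OC)cc(OCOC)c2C1 | intermediate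
11 | 5-methoxy-3-(methoxymethoxy)-2-[(2R)-5-methyl-2-(prop-1-en-2-yl)hex-4-en-1-yl]phenol | C=C(C)[C@H](CC=C(C)C)Cc1c(O)cc(OC)cc1OCOC | intermediate
12 | 2,4-dihydroxybenzaldehyde | O=Cc1ccc(O)cc1O | starting material
13 | 2,4-bis(methoxymethoxy)benzaldehyde | O=Cc1ccc(OCOC)cc1OCOC | intermediate
14 | (2E)-3-[2,4-bis(methoxymethoxy)phenyl]-N-methoxy-N-methylprop-2-enamide | CON(C)C(=O)/C=C/c1ccc(OCOC)cc1OCOC | intermediate
15 | lithium 4-lithio-5-methoxy-3-(methoxymethoxy)-2-[(2R)-5-methyl-2-(prop-1-en-2-yl)hex-4-en-1-yl]phenolate (dilithio arene, not isolated) | C=C(C)[C@H](CC=C(C)C)Cc1c(O[Li])cc(OC)c([Li])c1OCOC | intermediate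
16 | (2E)-3-[2,4-bis(methoxymethoxy)phenyl]-1-{4-hydroxy-6-methoxy-2-(methoxymethoxy)-3-[(2R)-5-methyl-2-(prop-1-en-2-yl)hex-4-en-1-yl]phenyl}prop-2-en-1-one | C=C(C)[C@H](CC=C(C)C)Cc1c(O)cc(OC)c(C(=O)/C=C/c2ccc(OCOC)cc2OCOC)c1OCOC | intermediate
17 | kuraridin | C=C(C)[C@H](CC=C(C)C)Cc1c(O)cc(OC)c(C(=O)/C=C/c2ccc(O)cc2O)c1O | target

**Totals**
Total step count: 10. Longest linear sequence: 7 (steps 1, 2, 3, 5, 6, 9, 10).

**Steps most likely to fail, with fallbacks**

Step 5 is the main risk. The trioxygenated quinone methide 8 can be attacked by the phenoxide of unreacted 5 (diarylmethane oligomers) or by the free carbene. The dienal could also react at its δ-carbon, and the sense and level of induction are untested for this pair. The fallback sets out from sulfone 5 and comes back at phenol 11, replacing steps 4 to 6 with auxiliary-controlled enolate chemistry of normal polarity. Commercial 5-methylhex-4-enoic acid is joined to (S)-4-benzyloxazolidin-2-one (PivCl, Et3N; then the lithiated oxazolidinone) to give acyl oxazolidinone F1. Its sodium enolate (NaN(SiMe3)2, 2.2 equiv of enolate, THF, −78 °C) deprotonates 5, sulfinate leaves, and the enolate alkylates the quinone methide on the face away from the benzyl group to give benzylated imide F2 with the (2R) centre. MeNH(OMe)·HCl/AlMe3 converts F2 into Weinreb amide F3, and MeMgBr (excess, 0 °C) gives methyl ketone F4. Non-basic methylenation with Cp2TiMe2 (excess, toluene, 65 °C) keeps the α-stereocentre and gives 11.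

Step 6 can fail because the aluminium hemiacetal of an aryl ester may collapse early and be over-reduced to the primary alcohol, or because aluminium salts interfere with the ylide. The fallback sets out from lactone 9 and comes back at lactol 10. The lactone is opened with MeNH(OMe)·HCl/AlMe3 to hydroxy Weinreb amide F5, whose chelated adduct with LiAlH4 (THF, −40 °C) cannot over-reduce. Work-up gives the hydroxy aldehyde in ring–chain equilibrium with 10, which is isolated and then treated with Ph3P=CMe2 in a separate operation as in step 6.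

Step 9 can fail because ring lithiation of a lithium phenoxide is slow, so benzylic or allylic metalation and butyl addition to 14 may compete. The fallback sets out from phenol 11 and comes back at target 17, making the enone by aldol condensation instead of acylation with the enamide. 11 is capped (NaH, MOMCl) to give bis-MOM ether F6, which lithiates cleanly between OMOM and OMe (n-BuLi, THF, 0 °C). Quenching with N-methoxy-N-methylacetamide gives acetophenone F7. Claisen–Schmidt condensation with aldehyde 13 (KOH, EtOH, rt) gives tetrakis-MOM chalcone F8, and 3 M aq HCl/MeOH at rt gives 17.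

**Further compounds**
F1 | step 5 | (4S)-4-benzyl-3-(5-methylhex-4-enoyl)-1,3-oxazolidin-2-one | CC(C)=CCCC(=O)N1[C@@H](Cc2ccccc2)COC1=O
F2 | step 5 | (4S)-4-benzyl-3-[(2R)-2-{[2-hydroxy-4-methoxy-6-(methoxymethoxy)phenyl]methyl}-5-methylhex-4-enoyl]-1,3-oxazolidin-2-one | CC(C)=CC[C@H](Cc1c(O)cc(OC)cc1OCOC)C(=O)N1[C@@H](Cc2ccccc2)COC1=O
F3 | step 5 | (2R)-2-{[2-hydroxy-4-methoxy-6-(methoxymethoxy)phenyl]methyl}-N-methoxy-N,5-dimethylhex-4-enamide | CC(C)=CC[C@H](Cc1c(O)cc(OC)cc1OCOC)C(=O)N(C)OC
F4 | step 5 | (3R)-3-{[2-hydroxy-4-methoxy-6-(methoxymethoxy)phenyl]methyl}-6-methylhept-5-en-2-one | CC(C)=CC[C@H](Cc1c(O)cc(OC)cc1OCOC)C(C)=O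
F5 | step 6 | (3S)-3-{[2-hydroxy-4-methoxy-6-(methoxymethoxy)phenyl]methyl}-N-methoxy-N,4-dimethylpent-4-enamide | C=C(C)[C@H](CC(=O)N(C)OC)Cc1c(O)cc(OC)cc1OCOC
F6 | step 9 | 5-methoxy-1,3-bis(methoxymethoxy)-2-[(2R)-5-methyl-2-(prop-1-en-2-yl)hex-4-en-1-yl]benzene | C=C(C)[C@H](CC=C(C)C)Cc1c(OCOC)cc(OC)cc1OCOC
F7 | step 9 | 1-{6-methoxy-2,4-bis(methoxymethoxy)-3-[(2R)-5-methyl-2-(prop-1-en-2-yl)hex-4-en-1-yl]phenyl}ethan-1-one | C=C(C)[C@H](CC=C(C)C)Cc1c(OCOC)cc(OC)c(C(C)=O)c1OCOC
F8 | step 9 | (2E)-3-[2,4-bis(methoxymethoxy)phenyl]-1-{6-methoxy-2,4-bis(methoxymethoxy)-3-[(2R)-5-methyl-2-(prop-1-en-2-yl)hex-4-en-1-yl]phenyl}prop-2-en-1-one | C=C(C)[C@H](CC=C(C)C)Cc1c(OCOC)cc(OC)c(C(=O)/C=C/c2ccc(OCOC)cc2OCOC)c1OCOC
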